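**Remark on the chemistry.** Lignan numbering is used for target atoms: C7/C7' are the benzylic carbons, C8/C8' the ring methines, C9 the CH2OH carbon, C9' the ring CH2. Ar = 3-methoxy-4-(triisopropylsilyloxy)phenyl in names. Stereochemical outcomes are predictions from mechanism and analogy, not measured results.

**Plan**

1. Retrosynthesis: the C9 carbinol is taken back to a formyl group (via a lactol to O7'). The C7–C8 bond of the tetrahydrofuran is then cut by a retro-[1,3] O-to-C shift to a seven-membered 4,5-dihydro-1,3-dioxepine. This ring is cut at its C6=C7 enol ether bond (metathesis) and its acetal C–O bond, and finally at C7'–C8' (aldol).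
2. Enabling feature: in the tetrahydrofuran, C7 is a benzylic O-bearing carbon (latent aryl-stabilised oxocarbenium, O=C7) and C8–C9 is a latent enol at the aldehyde level. Tying the C9 oxygen back onto C7 gives the cyclic vinyl acetal O1–C2(Ar)–O3–C4–C5–C6=C7, whose heterolysis at C2–O1 releases both partners, held together by C4–C5.
3. Forward order: Evans crotonate aldol (C7'–C8'), reduction to the alcohol, mixed allyl acetal, propenyl acetal, ring-closing metathesis to the seven-membered ring, TMSOTf contraction to the tetrahydrofuran-3-carbaldehyde, then in one flask desilylation/epimerisation into a temporary cis-fused lactol and NaBH4 opening to the diol.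
4. Stereochemistry: C7' and C8' come from the (S)-benzyloxazolidinone syn-aldol; C7 from the kinetic ring contraction (aryl trans to the C8' substituent); C8 by base epimerisation funnelled into the cis-fused lactol ring, which is then cleaved.

Key step: step 10

**Step 1**
Reactants: 1 vanillin
Product: 2 3-methoxy-4-(triisopropylsilyloxy)benzaldehyde (ArCHO)
Conditions: TIPSCl (1.1 equiv), imidazole (2.2 equiv), DMF, rt
Reagents that add atoms: triisopropylsilyl chloride, CC(C)[Si](Cl)(C(C)C)C(C)C
Why: Silylation of the phenol gives a fluoride-labile aryl silyl ether that should tolerate the Lewis acids and hydrides used later.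

**Step 2**
Reactants: 3 (S)-4-benzyloxazolidin-2-one; 4 (E)-but-2-enoyl chloride
Product: 5 (S)-4-benzyl-3-[(E)-but-2-enoyl]oxazolidin-2-one
Conditions: n-BuLi (1.0 equiv), THF, −78 °C; then 4, −78 to 0 °C
Reagents that add atoms: none
Why: N-Acylation of the lithiated oxazolidinone with the acid chloride installs the Evans auxiliary on the four-carbon unit that becomes C9', C8' and C8.

**Step 3**
Reactants: 5 crotonyl imide; 2 ArCHO
Product: 7 (S)-4-benzyl-3-{(2S)-2-[(S)-Ar(hydroxy)methyl]but-3-enoyl}oxazolidin-2-one, via Z-dibutylboron dienolate 6 (not isolated)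
Conditions: Bu2BOTf (1.2 equiv), Et3N (1.4 equiv), CH2Cl2, −78 to 0 °C; 2, −78 to 0 °C; then pH 7 buffer, MeOH, H2O2, 0 °C
Reagents that add atoms: none
Why: Evans syn-aldol of the boron dienolate, which reacts at its α-carbon through a Zimmerman–Traxler chair on the face away from the benzyl group, should set C8' and C7' as (2S,3S) and leave the deconjugated vinyl group.

**Step 4**
Reactants: 7 aldol adduct
Product: 8 (S)-4-benzyl-3-{(2S)-2-[(S)-Ar(tert-butyldimethylsilyloxy)methyl]but-3-enoyl}oxazolidin-2-one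
Conditions: TBSOTf (1.3 equiv), 2,6-lutidine (2 equiv), CH2Cl2, 0 °C
Reagents that add atoms: tert-butyldimethylsilyl triflate, CC(C)(C)[Si](C)(C)OS(=O)(=O)C(F)(F)F
Why: Silylation of the secondary benzylic alcohol with a silyl triflate and a hindered weak base masks O7' without epimerising the α-vinyl imide.

**Step 5**
Reactants: 8 silyl ether
Product: 9 (2R)-2-[(S)-Ar(tert-butyldimethylsilyloxy)methyl]but-3-en-1-ol
Conditions: LiBH4 (2 equiv), MeOH (2 equiv), THF, 0 °C
Reagents that add atoms: none
Why: Reductive removal of the Evans auxiliary (imide to primary alcohol) turns the imide carbonyl into the C9' carbinol without touching the stereocentres or silyl ethers.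

**Step 6**
Reactants: 2 ArCHO
Product: 10 4-[bis(allyloxy)methyl]-2-methoxy-1-(triisopropylsilyloxy)benzene (diallyl acetal of 2)
Conditions: allyloxytrimethylsilane (2.5 equiv), TMSOTf (2 mol%), CH2Cl2, −78 °C; pyridine quench
Reagents that add atoms: allyloxytrimethylsilane, C=CCO[Si](C)(C)C
Why: Noyori acetalisation (aldehyde plus alkyl silyl ether, catalytic TMSOTf) gives the acetal under aprotic conditions that spare the aryl silyl ether.

**Step 7**
Reactants: 9 alcohol; 10 diallyl acetal (3 equiv)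
Product: 11 mixed acetal ArCH(O-allyl)[O-CH2-CH(CH=CH2)-CH(OTBS)Ar] (both epimers at the acetal carbon)
Conditions: PPTS (5 mol%), toluene, 40 °C, reduced pressure; Et3N quench
Reagents that add atoms: none
Why: Acid-catalysed transacetalisation of the electron-rich benzylic acetal, driven by excess 10 and removal of allyl alcohol, should give the mixed acetal, whose new acetal centre is planarised later and need not be controlled.

**Step 8**
Reactants: 11 mixed allyl acetal
Product: 12 mixed acetal ArCH[O-(E)-prop-1-enyl][O-CH2-CH(CH=CH2)-CH(OTBS)Ar]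
Conditions: [Ir(cod)(PMePh2)2]PF6 (3 mol%, activated with H2, then degassed), THF, rt
Reagents that add atoms: none
Why: Iridium hydride isomerisation of the allyl ether through a π-allyl hydride gives the (E)-propenyl ether, while the hindered C8' vinyl group with its single tertiary allylic hydrogen is expected to react much more slowly.

**Step 9**
Reactants: 12 propenyl acetal
Product: 13 (5R)-2-Ar-5-[(S)-Ar(tert-butyldimethylsilyloxy)methyl]-4,5-dihydro-1,3-dioxepine (both C2 epimers)
Conditions: second-generation Grubbs catalyst (5 mol%), toluene (0.005 M), 70 °C; filtration through Et3N-deactivated silica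
Reagents that add atoms: none
Why: Ring-closing metathesis of an enol ether with a terminal alkene, in which the ruthenium alkylidene loads on the vinyl group and closes onto the propenyl ether with loss of propene, should give the seven-membered cyclic Z-enol ether without touching a stereocentre.

**Step 10**
Reactants: 13 4,5-dihydro-1,3-dioxepine
Product: 15 (2S,3R,4R)-2-Ar-4-[(S)-Ar(tert-butyldimethylsilyloxy)methyl]tetrahydrofuran-3-carbaldehyde (2,3-cis-3,4-trans), via oxocarbenium silyl enol ether ion pair 14 (not isolated)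
Conditions: TMSOTf (0.2 equiv), CH2Cl2, −78 °C; Et3N quench at −78 °C
Reagents that add atoms: none
Why: TMSOTf silylates the enol-ether oxygen O1 and the benzylic acetal bond C2–O1 ionises to the aryl-stabilised oxocarbenium ion (C2=O3) and the Z-silyl enol ether of ion pair 14, still joined through C4–C5; the enol carbon C6 then adds to C2 and loss of the silyl cation frees the aldehyde, so the seven-membered ring contracts to the tetrahydrofuran with O1–C7 extruded as the formyl group. The closest known reaction type is the Lewis acid-mediated [1,3] O-to-C ring contraction of 4,5-dihydro-1,3-dioxepines to tetrahydrofuran-3-carbaldehydes, a vinyl acetal relative of the Petasis–Ferrier rearrangement. The tetrahydrofuran closes by C–C bond formation in a 5-endo-trig mode at the oxocarbenium carbon (enol-exo at the nucleophile). C3 (lignan C8) is controlled by the C5 stereocentre, since allylic 1,3-strain holds C5–H in the plane of the Z-enol ether and the tethered electrophile adds anti to the bulky aryl(silyloxy)methyl group (3,4-trans); C2 (lignan C7) is controlled by the compact synclinal contact ion pair favoured at −78 °C, which puts aryl cis to formyl (2,3-cis) and therefore trans to the C4 substituent, as the target requires. Both acetal epimers of 13 converge because C2 is planarised. The step needs ionisation at O1–C2 and not O3–C2 (secured by the enol ether oxygen being the better leaving group) and kinetic control (secured by low temperature and an amine quench before warming, which should prevent equilibration to the all-trans isomer and spare the benzylic silyl ether).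

**Step 11**
Reactants: 15 tetrahydrofuran-3-carbaldehyde
Product: 19 target, via desilylated 2,3-cis-3,4-trans aldehyde 16 (not isolated), via 2,3-trans-3,4-cis hydroxy aldehyde 17 (not isolated), via cis-fused lactol 18 (not isolated)
Conditions: Bu4NF (3.5 equiv), THF, 0 °C to rt; AcOH (3.5 equiv), 0 °C; then MeOH, NaBH4 (4 equiv), 0 °C
Reagents that add atoms: none
Why: Fluoride removes all three silyl groups and the basic medium epimerises the enolisable C3 (C8) aldehyde, which should drain into the cis-fused five-membered lactol with O7' (a trans-fused bicyclo[3.3.0] lactol being too strained), so this temporary ring sets C8 relative to C8', and after neutralisation NaBH4 reduces the lactol through its open form faster than it can epimerise back, giving the C9 primary alcohol and freeing the C7' hydroxyl (desilylation, epimerisation and lactol reduction in one flask).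

**Compound list**

1 | vanillin (4-hydroxy-3-methoxybenzaldehyde) | COc1cc(C=O)ccc1O | starting material
2 | 3-methoxy-4-(triisopropylsilyloxy)benzaldehyde | COc1cc(C=O)ccc1O[Si](C(C)C)(C(C)C)C(C)C | intermediate
3 | (S)-4-benzyloxazolidin-2-one | O=C1OC[C@H](Cc2ccccc2)N1 | starting material
4 | (E)-but-2-enoyl chloride | C/C=C/C(Cl)=O | starting material
5 | (S)-4-benzyl-3-[(E)-but-2-enoyl]oxazolidin-2-one | C/C=C/C(=O)N1C(=O)OC[C@@H]1Cc1ccccc1 | intermediate
6 | Z-dibutylboron dienolate of 5 (not isolated) | C=C/C=C(\OB(CCCC)CCCC)N1C(=O)OC[C@@H]1Cc1ccccc1 | intermediate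
7 | (S)-4-benzyl-3-{(2S)-2-[(S)-Ar(hydroxy)methyl]but-3-enoyl}oxazolidin-2-one | C=C[C@@H]([C@H](O)c1ccc(O[Si](C(C)C)(C(C)C)C(C)C)c(OC)c1)C(=O)N1C(=O)OC[C@@H]1Cc1ccccc1 | intermediate
8 | (S)-4-benzyl-3-{(2S)-2-[(S)-Ar(tert-butyldimethylsilyloxy)methyl]but-3-enoyl}oxazolidin-2-one | C=C[C@@H]([C@H](O[Si](C)(C)C(C)(C)C)c1ccc(O[Si](C(C)C)(C(C)C)C(C)C)c(OC)c1)C(=O)N1C(=O)OC[C@@H]1Cc1ccccc1 | intermediate
9 | (2R)-2-[(S)-Ar(tert-butyldimethylsilyloxy)methyl]but-3-en-1-ol | C=C[C@@H]([C@H](O[Si](C)(C)C(C)(C)C)c1ccc(O[Si](C(C)C)(C(C)C)C(C)C)c(OC)c1)CO | intermediate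
10 | 4-[bis(allyloxy)methyl]-2-methoxy-1-(triisopropylsilyloxy)benzene | C=CCOC(OCC=C)c1ccc(O[Si](C(C)C)(C(C)C)C(C)C)c(OC)c1 | intermediate
11 | mixed allyl acetal of 2 with alcohol 9 (both acetal epimers) | C=C[C@@H]([C@H](O[Si](C)(C)C(C)(C)C)c1ccc(O[Si](C(C)C)(C(C)C)C(C)C)c(OC)c1)COC(OCC=C)c1ccc(O[Si](C(C)C)(C(C)C)C(C)C)c(OC)c1 | intermediate
12 | mixed (E)-prop-1-enyl acetal of 2 with alcohol 9 (both acetal epimers) | C=C[C@@H]([C@H](O[Si](C)(C)C(C)(C)C)c1ccc(O[Si](C(C)C)(C(C)C)C(C)C)c(OC)c1)COC(O/C=C/C)c1ccc(O[Si](C(C)C)(C(C)C)C(C)C)c(OC)c1 | intermediate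
13 | (5R)-2-Ar-5-[(S)-Ar(tert-butyldimethylsilyloxy)methyl]-4,5-dihydro-1,3-dioxepine (both C2 epimers) | COc1cc(C2OC=C[C@@H]([C@H](O[Si](C)(C)C(C)(C)C)c3ccc(O[Si](C(C)C)(C(C)C)C(C)C)c(OC)c3)CO2)ccc1O[Si](C(C)C)(C(C)C)C(C)C | intermediate
14 | ring-opened ion pair: aryl oxocarbenium triflate carrying the Z-trimethylsilyl enol ether (not isolated) | C[Si](C)(C)O/C=C\[C@@H]([C@H](O[Si](C)(C)C(C)(C)C)c1ccc(O[Si](C(C)C)(C(C)C)C(C)C)c(OC)c1)C[O+]=Cc1ccc(O[Si](C(C)C)(C(C)C)C(C)C)c(OC)c1.[O-]S(=O)(=O)C(F)(F)F | intermediate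
15 | (2S,3R,4R)-2-Ar-4-[(S)-Ar(tert-butyldimethylsilyloxy)methyl]tetrahydrofuran-3-carbaldehyde | COc1cc([C@@H](O[Si](C)(C)C(C)(C)C)[C@H]2CO[C@H](c3ccc(O[Si](C(C)C)(C(C)C)C(C)C)c(OC)c3)[C@@H]2C=O)ccc1O[Si](C(C)C)(C(C)C)C(C)C | intermediate
16 | (2S,3R,4R)-2-(4-hydroxy-3-methoxyphenyl)-4-[(S)-hydroxy(4-hydroxy-3-methoxyphenyl)methyl]tetrahydrofuran-3-carbaldehyde (not isolated) | COc1cc([C@@H](O)[C@H]2CO[C@H](c3ccc(O)c(OC)c3)[C@@H]2C=O)ccc1O | intermediate
17 | (2S,3S,4R)-2-(4-hydroxy-3-methoxyphenyl)-4-[(S)-hydroxy(4-hydroxy-3-methoxyphenyl)methyl]tetrahydrofuran-3-carbaldehyde (not isolated) | COc1cc([C@@H](O)[C@H]2CO[C@H](c3ccc(O)c(OC)c3)[C@H]2C=O)ccc1O | intermediate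
18 | cis-fused 2,6-bis(4-hydroxy-3-methoxyphenyl)-3,7-dioxabicyclo[3.3.0]octan-4-ol, aryl groups exo (C9 lactol of the target onto O7'; anomers; not isolated) | OC1O[C@H](c2ccc(O)c(OC)c2)[C@H]2CO[C@H](c3ccc(O)c(OC)c3)[C@@H]12 | intermediate
19 | target, (7S,8R,7'S,8'R) | COc1cc([C@@H](O)[C@H]2CO[C@H](c3ccc(O)c(OC)c3)[C@H]2CO)ccc1O | target

**Step count and risks**

Total: 11 steps. Longest linear sequence: 9 steps (1, 3, 4, 5, 7, 8, 9, 10, 11).

Steps most likely to fail:

Step 10. The ion pair may escape kinetic control (re-ionisation and equilibration toward the all-trans tetrahydrofuran, that is poor facial selectivity at C7), or the benzylic silyl ether may ionise under the Lewis acid. The fallback sets out from 9, builds the ring by classical lignan lactone chemistry and comes back at 19. Hydroboration–oxidation of the vinyl group (9-BBN; NaBO3·4H2O) gives (2R)-2-[(S)-Ar(tert-butyldimethylsilyloxy)methyl]butane-1,4-diol F1. Oxidative lactonisation at the less hindered primary alcohol (TEMPO, PhI(OAc)2) gives (4R)-4-[(S)-Ar(tert-butyldimethylsilyloxy)methyl]dihydrofuran-2(3H)-one F2. Deprotonation with LiN(SiMe3)2 (THF, −78 °C) and aldol addition to 2, trans to the β-substituent, gives the (3S,4R)-3-[Ar(hydroxy)methyl] lactone F3 (carbinol epimers). LiBH4 reduction gives the triol (2R,3R)-2-[Ar(hydroxy)methyl]-3-[(S)-Ar(tert-butyldimethylsilyloxy)methyl]butane-1,4-diol F4. Camphorsulfonic acid (catalytic, CH2Cl2, 0 °C) closes the tetrahydrofuran through the aryl-stabilised C7 cation, with the 2,3-trans arrangement expected, to give the tris-silyl ether of the target, F5. Bu4NF then gives 19.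

Step 8. The iridium hydride may also move the C8' vinyl group into conjugation, which would erase the C8' stereocentre, and the propenyl ether may later load the ruthenium catalyst unproductively. The fallback sets out from 9 (with 2 as the acetal source), avoids any isomerisation catalyst and comes back at 13. Aldehyde 2 is converted (2-(phenylselanyl)ethoxytrimethylsilane, catalytic TMSOTf) into its bis[2-(phenylselanyl)ethyl] acetal F6. PPTS-catalysed exchange with 9 gives the mixed 2-(phenylselanyl)ethyl acetal F7. Oxidation at selenium (NaIO4, NaHCO3, aqueous MeOH) gives the mixed 2-(phenylseleninyl)ethyl acetal F8. Thermal syn-elimination (i-Pr2NEt, toluene, 80 °C) gives the mixed vinyl acetal F9. Ring-closing metathesis of this vinyl ether (second-generation Grubbs catalyst, toluene, 70 °C) gives 13.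

Step 11. Under fluoride and phenoxide the epimerisation may stay incomplete so that the hydride traps the wrong C8 epimer, C7 may scramble by β-elimination and re-addition of the ring oxygen, or the free phenols may enter quinone methide side reactions. The fallback sets out from 15, moves the temporary ring to the lactone oxidation level with the phenols still silylated and every intermediate isolated, and comes back at 19. Pinnick oxidation (NaClO2, NaH2PO4, 2-methylbut-2-ene) gives the (2S,3R,4R)-tetrahydrofuran-3-carboxylic acid F10, and Me3SiCHN2 gives its methyl ester F11. HF·pyridine removes only the benzylic silyl ether to give the hydroxy ester F12. DBU (toluene, 80 °C) epimerises the ester α-carbon and the cis isomer lactonises to the cis-fused bis(triisopropylsilyl) lactone F13. LiBH4 opens it to the bis(triisopropylsilyl) ether of the target, F14, and Bu4NF gives 19.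

**Further compounds**

F1 | step 10 | (2R)-2-[(S)-Ar(tert-butyldimethylsilyloxy)methyl]butane-1,4-diol | OCC[C@@H]([C@H](O[Si](C)(C)C(C)(C)C)c1ccc(O[Si](C(C)C)(C(C)C)C(C)C)c(OC)c1)CO
F2 | step 10 | (4R)-4-[(S)-Ar(tert-butyldimethylsilyloxy)methyl]dihydrofuran-2(3H)-one | O=C1C[C@@H]([C@H](O[Si](C)(C)C(C)(C)C)c2ccc(O[Si](C(C)C)(C(C)C)C(C)C)c(OC)c2)CO1
F3 | step 10 | (3S,4R)-3-[Ar(hydroxy)methyl]-4-[(S)-Ar(tert-butyldimethylsilyloxy)methyl]dihydrofuran-2(3H)-one | O=C1[C@H](C(O)c2ccc(O[Si](C(C)C)(C(C)C)C(C)C)c(OC)c2)[C@@H]([C@H](O[Si](C)(C)C(C)(C)C)c2ccc(O[Si](C(C)C)(C(C)C)C(C)C)c(OC)c2)CO1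
F4 | step 10 | (2R,3R)-2-[Ar(hydroxy)methyl]-3-[(S)-Ar(tert-butyldimethylsilyloxy)methyl]butane-1,4-diol | OC[C@H](C(O)c1ccc(O[Si](C(C)C)(C(C)C)C(C)C)c(OC)c1)[C@@H]([C@H](O[Si](C)(C)C(C)(C)C)c1ccc(O[Si](C(C)C)(C(C)C)C(C)C)c(OC)c1)CO
F5 | step 10 | 7'-O-tert-butyldimethylsilyl 4,4'-bis-O-triisopropylsilyl ether of the target | COc1cc([C@@H](O[Si](C)(C)C(C)(C)C)[C@H]2CO[C@H](c3ccc(O[Si](C(C)C)(C(C)C)C(C)C)c(OC)c3)[C@H]2CO)ccc1O[Si](C(C)C)(C(C)C)C(C)C
F6 | step 8 | bis[2-(phenylselanyl)ethyl] acetal of 2 | COc1cc(C(OCC[Se]c2ccccc2)OCC[Se]c2ccccc2)ccc1O[Si](C(C)C)(C(C)C)C(C)C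
F7 | step 8 | mixed 2-(phenylselanyl)ethyl acetal of 2 with alcohol 9 | C=C[C@@H]([C@H](O[Si](C)(C)C(C)(C)C)c1ccc(O[Si](C(C)C)(C(C)C)C(C)C)c(OC)c1)COC(OCC[Se]c1ccccc1)c1ccc(O[Si](C(C)C)(C(C)C)C(C)C)c(OC)c1
F8 | step 8 | mixed 2-(phenylseleninyl)ethyl acetal of 2 with alcohol 9 (selenoxide of F7) | C=C[C@@H]([C@H](O[Si](C)(C)C(C)(C)C)c1ccc(O[Si](C(C)C)(C(C)C)C(C)C)c(OC)c1)COC(OCC[Se](=O)c1ccccc1)c1ccc(O[Si](C(C)C)(C(C)C)C(C)C)c(OC)c1
F9 | step 8 | mixed vinyl acetal of 2 with alcohol 9 | C=C[C@@H]([C@H](O[Si](C)(C)C(C)(C)C)c1ccc(O[Si](C(C)C)(C(C)C)C(C)C)c(OC)c1)COC(OC=C)c1ccc(O[Si](C(C)C)(C(C)C)C(C)C)c(OC)c1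
F10 | step 11 | (2S,3R,4R)-2-Ar-4-[(S)-Ar(tert-butyldimethylsilyloxy)methyl]tetrahydrofuran-3-carboxylic acid | COc1cc([C@@H](O[Si](C)(C)C(C)(C)C)[C@H]2CO[C@H](c3ccc(O[Si](C(C)C)(C(C)C)C(C)C)c(OC)c3)[C@@H]2C(=O)O)ccc1O[Si](C(C)C)(C(C)C)C(C)C
F11 | step 11 | methyl ester of F10 | COc1cc([C@@H](O[Si](C)(C)C(C)(C)C)[C@H]2CO[C@H](c3ccc(O[Si](C(C)C)(C(C)C)C(C)C)c(OC)c3)[C@@H]2C(=O)OC)ccc1O[Si](C(C)C)(C(C)C)C(C)C
F12 | step 11 | methyl (2S,3R,4R)-2-Ar-4-[(S)-Ar(hydroxy)methyl]tetrahydrofuran-3-carboxylate | COc1cc([C@@H](O)[C@H]2CO[C@H](c3ccc(O[Si](C(C)C)(C(C)C)C(C)C)c(OC)c3)[C@@H]2C(=O)OC)ccc1O[Si](C(C)C)(C(C)C)C(C)C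
F13 | step 11 | cis-fused 2,6-di-Ar-3,7-dioxabicyclo[3.3.0]octan-4-one, aryl groups exo | O=C1O[C@H](c2ccc(O[Si](C(C)C)(C(C)C)C(C)C)c(OC)c2)[C@H]2CO[C@H](c3ccc(O[Si](C(C)C)(C(C)C)C(C)C)c(OC)c3)[C@@H]12
F14 | step 11 | 4,4'-bis-O-triisopropylsilyl ether of the target | COc1cc([C@@H](O)[C@H]2CO[C@H](c3ccc(O[Si](C(C)C)(C(C)C)C(C)C)c(OC)c3)[C@H]2CO)ccc1O[Si](C(C)C)(C(C)C)C(C)C
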